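Everything rests on disconnecting the C3–C1' bond between pyranone ring C and the pentasubstituted ring B, together with the O1–C2 bond. In one operation Tl(NO3)3 oxidises a chalcone carrying a free ring A hydroxyl ortho to the ketone: ring B, whose oxygens at C2' and C4' lie ortho and para to C1' and stabilise a bridged cation, shifts from the future C2 to C3, and acid then closes ring C. The precursor chalcone comes from dibenzylated phloroacetophenone and a ring B aldehyde bearing two benzyl ethers, the C5' methoxyl and a C6' bromine, a placeholder for the thallium-sensitive prenyl group, which is coupled on afterwards, before debenzylation.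

Key step: step 8

Remark: atom labels follow isoflavone numbering (ring A is the benzo ring C5–C8, ring C the pyranone, ring B C1'–C6'); the target has no stereocentre and the C3–C1' axis is not treated as a stereogenic element.
Remark: 3-bromo-4,5-dihydroxybenzaldehyde is taken as commercially available (it is also one AlCl3/pyridine demethylation away from 5-bromovanillin).
Remark: the ring B aldehyde is assembled with the bromine in place from the outset, because benzylation of 2,4,5-trihydroxybenzaldehyde would leave the chelated 2-hydroxyl, not the 5-hydroxyl, free, and bromination of a 2,4-dialkoxybenzaldehyde would compete at C3 and by ipso attack at the formyl carbon.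
Remark: thallium salts are highly toxic; step 8 is the only step that uses them.

Step 1
Reactants: 1 2,4,6-trihydroxyacetophenone; 2 benzyl bromide
Product: 3 1-[2,4-bis(benzyloxy)-6-hydroxyphenyl]ethanone
Conditions: BnBr (2.1 equiv), K2CO3, DMF, rt
Reagents that add atoms: benzyl bromide (compound 2), BrCc1ccccc1
Why: Williamson etherification in which the para hydroxyl and one ortho hydroxyl are alkylated while the remaining ortho hydroxyl, locked in a hydrogen bond to the ketone, should stay free.

Step 2
Reactants: 4 3-bromo-4,5-dihydroxybenzaldehyde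
Product: 5 3-bromo-5-hydroxy-4-methoxybenzaldehyde
Conditions: MeI (1.05 equiv), Li2CO3 (1.1 equiv), DMF, 40 °C
Reagents that add atoms: iodomethane, CI
Why: Chemoselective Williamson methylation, since the 4-hydroxyl (para to the formyl group, ortho to bromine) is much the more acidic phenol and a weak base with one equivalent of iodomethane should alkylate it alone.

Step 3
Reactants: 5 3-bromo-5-hydroxy-4-methoxybenzaldehyde; 2 benzyl bromide
Product: 6 3-(benzyloxy)-5-bromo-4-methoxybenzaldehyde
Conditions: BnBr, K2CO3, DMF, rt
Reagents that add atoms: benzyl bromide (compound 2), BrCc1ccccc1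
Why: Williamson etherification of the only remaining phenol.

Step 4
Reactants: 6 3-(benzyloxy)-5-bromo-4-methoxybenzaldehyde
Product: 8 3-(benzyloxy)-5-bromo-4-methoxyphenol, via aryl formate 7 (not isolated)
Conditions: mCPBA, CH2Cl2, rt; aq. NaHCO3 wash; then K2CO3 (cat.), MeOH, rt
Reagents that add atoms: 3-chloroperoxybenzoic acid (mCPBA), O=C(OO)c1cccc(Cl)c1
Why: Baeyer–Villiger oxidation in which the oxygenated aryl group should migrate in preference to hydride, followed by methanolysis of the aryl formate (a Dakin-type change of CHO into OH).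

Step 5
Reactants: 8 3-(benzyloxy)-5-bromo-4-methoxyphenol; 2 benzyl bromide
Product: 9 1,5-bis(benzyloxy)-3-bromo-2-methoxybenzene
Conditions: BnBr, K2CO3, DMF, rt
Reagents that add atoms: benzyl bromide (compound 2), BrCc1ccccc1
Why: Williamson etherification of the new phenol.

Step 6
Reactants: 9 1,5-bis(benzyloxy)-3-bromo-2-methoxybenzene
Product: 11 2,4-bis(benzyloxy)-6-bromo-5-methoxybenzaldehyde, via aryl iminium salt 10 (not isolated)
Conditions: POCl3, DMF, 0 to 80 °C; then H2O, 50 °C
Reagents that add atoms: N,N-dimethylformamide, CN(C)C=O; water, O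
Why: Vilsmeier–Haack formylation, in which the free position next to bromine is para to one benzyloxy group and ortho to the other, whereas the alternative position lies between the two benzyloxy groups and is more shielded, so the chloroiminium ion should attack next to bromine as it is known to do with bromo-substituted resorcinol diethers.

Step 7
Reactants: 3 1-[2,4-bis(benzyloxy)-6-hydroxyphenyl]ethanone; 11 2,4-bis(benzyloxy)-6-bromo-5-methoxybenzaldehyde
Product: 12 (E)-1-[2,4-bis(benzyloxy)-6-hydroxyphenyl]-3-[2,4-bis(benzyloxy)-6-bromo-5-methoxyphenyl]prop-2-en-1-one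
Conditions: KOH (50% aq.), EtOH/THF, rt to 40 °C
Reagents that add atoms: none
Why: Claisen–Schmidt condensation, in which the ketone enolate adds to the non-enolisable aldehyde and E1cB loss of water should give the conjugated (E)-enone under thermodynamic control.

Step 8
Reactants: 12 (E)-1-[2,4-bis(benzyloxy)-6-hydroxyphenyl]-3-[2,4-bis(benzyloxy)-6-bromo-5-methoxyphenyl]prop-2-en-1-one
Product: 14 5,7-bis(benzyloxy)-3-[2,4-bis(benzyloxy)-6-bromo-5-methoxyphenyl]chromen-4-one, via dimethyl acetal 13 (not isolated)
Conditions: Tl(NO3)3·3H2O (1.2 equiv), MeOH/HC(OMe)3/THF, rt; then 10% aq. HCl, 55 °C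
Reagents that add atoms: none
Why: Trivalent thallium adds to the enone carbon next to the ketone while methanol adds to the benzylic carbon; ring B then shifts to the thallium-bearing carbon through a phenonium ion as monovalent thallium leaves, and methanol traps the resulting oxocarbenium ion as dimethyl acetal 13, in which the C3–C1' bond is in place (its two methoxy groups come from methanol and leave again). The closest known reaction type is the Tl(NO3)3-mediated oxidative 1,2-aryl shift of ortho-hydroxychalcones to isoflavones. Ring C should close on acidification by attack of the free ring A hydroxyl on the oxocarbenium ion generated from the acetal (6-exo-trig, forming O1–C2), and elimination of the second methanol makes the pyranone fully conjugated. No stereocentre remains, because the only one formed (the aryl-bearing carbon of racemic 13) becomes sp2 C3. The step needs oxythallation of the single alkene and exclusive migration of ring B instead of aurone formation or oxidation of ring A; the benzyloxy groups ortho and para to the migrating carbon stabilise the phenonium ion, the orthoformate keeps the medium dry so that methanol is the nucleophile, and the bromine, unlike a prenyl group, is inert to trivalent thallium.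

Step 9
Reactants: 14 5,7-bis(benzyloxy)-3-[2,4-bis(benzyloxy)-6-bromo-5-methoxyphenyl]chromen-4-one; 15 prenylboronic acid pinacol ester
Product: 16 5,7-bis(benzyloxy)-3-[2,4-bis(benzyloxy)-5-methoxy-6-(3-methylbut-2-en-1-yl)phenyl]chromen-4-one
Conditions: 15 (2 equiv), Pd(dppf)Cl2 (10 mol %), K3PO4, THF/H2O (10:1), 70 °C
Reagents that add atoms: prenylboronic acid pinacol ester (compound 15), CC(C)=CCB1OC(C)(C)C(C)(C)O1
Why: Suzuki–Miyaura coupling in which, after oxidative addition of zerovalent palladium to the C6'–Br bond and transmetallation, the allylpalladium species should reductively eliminate through its primary carbon, the tertiary terminus being disfavoured by the two ortho substituents of the aryl group, to give the linear prenyl arene.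

Step 10
Reactants: 16 5,7-bis(benzyloxy)-3-[2,4-bis(benzyloxy)-5-methoxy-6-(3-methylbut-2-en-1-yl)phenyl]chromen-4-one
Product: 17 5,7-dihydroxy-3-[2,4-dihydroxy-5-methoxy-6-(3-methylbut-2-en-1-yl)phenyl]chromen-4-one (CNP0167499.0)
Conditions: BCl3 (1 M in CH2Cl2, 8 equiv), C6HMe5 (12 equiv), CH2Cl2, −78 °C; then H2O
Reagents that add atoms: none
Why: Lewis-acid cleavage of the four aryl benzyl ethers at low temperature, with pentamethylbenzene as a non-basic scavenger that should trap each benzyl cation by Friedel–Crafts alkylation before it reaches the prenyl alkene; the C5' methyl ether is not chelated to a carbonyl group and should survive, and the prenyl group has no ortho hydroxyl onto which it could cyclise.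

Compound list
1 | 2,4,6-trihydroxyacetophenone | CC(=O)c1c(O)cc(O)cc1O | starting material
2 | benzyl bromide | BrCc1ccccc1 | starting material
3 | 1-[2,4-bis(benzyloxy)-6-hydroxyphenyl]ethanone | CC(=O)c1c(O)cc(OCc2ccccc2)cc1OCc1ccccc1 | intermediate
4 | 3-bromo-4,5-dihydroxybenzaldehyde | O=Cc1cc(O)c(O)c(Br)c1 | starting material
5 | 3-bromo-5-hydroxy-4-methoxybenzaldehyde | COc1c(O)cc(C=O)cc1Br | intermediate
6 | 3-(benzyloxy)-5-bromo-4-methoxybenzaldehyde | COc1c(Br)cc(C=O)cc1OCc1ccccc1 | intermediate
7 | 3-(benzyloxy)-5-bromo-4-methoxyphenyl formate | COc1c(Br)cc(OC=O)cc1OCc1ccccc1 | intermediate (not isolated)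
8 | 3-(benzyloxy)-5-bromo-4-methoxyphenol | COc1c(Br)cc(O)cc1OCc1ccccc1 | intermediate
9 | 1,5-bis(benzyloxy)-3-bromo-2-methoxybenzene | COc1c(Br)cc(OCc2ccccc2)cc1OCc1ccccc1 | intermediate
10 | [2,4-bis(benzyloxy)-6-bromo-5-methoxyphenyl]methylidene(dimethyl)iminium dichlorophosphate | C[N+](C)=Cc1c(OCc2ccccc2)cc(OCc2ccccc2)c(OC)c1Br.[O-]P(=O)(Cl)Cl | intermediate (not isolated)
11 | 2,4-bis(benzyloxy)-6-bromo-5-methoxybenzaldehyde | COc1c(Br)c(C=O)c(OCc2ccccc2)cc1OCc1ccccc1 | intermediate
12 | (E)-1-[2,4-bis(benzyloxy)-6-hydroxyphenyl]-3-[2,4-bis(benzyloxy)-6-bromo-5-methoxyphenyl]prop-2-en-1-one | O=C(/C=C/c1c(OCc2ccccc2)cc(OCc2ccccc2)c(OC)c1Br)c1c(O)cc(OCc2ccccc2)cc1OCc1ccccc1 | intermediate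
13 | 1-[2,4-bis(benzyloxy)-6-hydroxyphenyl]-2-[2,4-bis(benzyloxy)-6-bromo-5-methoxyphenyl]-3,3-dimethoxypropan-1-one (racemic) | COC(OC)C(c1c(OCc2ccccc2)cc(OCc2ccccc2)c(OC)c1Br)C(=O)c1c(O)cc(OCc2ccccc2)cc1OCc1ccccc1 | intermediate (not isolated)
14 | 5,7-bis(benzyloxy)-3-[2,4-bis(benzyloxy)-6-bromo-5-methoxyphenyl]chromen-4-one | O=c1c(-c2c(OCc3ccccc3)cc(OCc3ccccc3)c(OC)c2Br)coc2cc(OCc3ccccc3)cc(OCc3ccccc3)c12 | intermediate
15 | prenylboronic acid pinacol ester, 4,4,5,5-tetramethyl-2-(3-methylbut-2-en-1-yl)-1,3,2-dioxaborolane | CC(C)=CCB1OC(C)(C)C(C)(C)O1 | starting material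
16 | 5,7-bis(benzyloxy)-3-[2,4-bis(benzyloxy)-5-methoxy-6-(3-methylbut-2-en-1-yl)phenyl]chromen-4-one | O=c1c(-c2c(OCc3ccccc3)cc(OCc3ccccc3)c(OC)c2CC=C(C)C)coc2cc(OCc3ccccc3)cc(OCc3ccccc3)c12 | intermediate
17 | 5,7-dihydroxy-3-[2,4-dihydroxy-5-methoxy-6-(3-methylbut-2-en-1-yl)phenyl]chromen-4-one | COc1c(O)cc(O)c(-c2coc3cc(O)cc(O)c3c2=O)c1CC=C(C)C | target

Total step count: 10. Longest linear sequence: 9 steps (from 4 through steps 2 to 10; the ring A branch joins at step 7).

Steps most likely to fail

Step 8. The trivalent thallium may oxidise the electron-rich ring A phenol, or that phenol may attack the thallated carbon and give an aurone, before the aryl shift occurs. Oxythallation may also be slow because the doubly ortho-substituted ring B is twisted out of conjugation with the alkene. The fallback inverts the order of ring closure and migration and uses no thallium. Setting out from chalcone 12, NaOAc in refluxing EtOH should isomerise it by intramolecular oxa-Michael addition to racemic 5,7-bis(benzyloxy)-2-[2,4-bis(benzyloxy)-6-bromo-5-methoxyphenyl]chroman-4-one F1. PhI(OAc)2 with catalytic H2SO4 in HC(OMe)3 should then bring about the known oxidative 2,3-aryl migration of flavanones (iodination of the enol ether at C3, shift of ring B from C2 to C3, loss of a proton) and deliver isoflavone 14, where the route is rejoined.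

Step 9. Oxidative addition into the doubly ortho-substituted, electron-rich C6'–Br bond may be slower than protodeboronation of the allylic boronate, and coupling through the tertiary terminus may give the 1,1-dimethylallyl isomer. The fallback builds the prenyl group in two stages, so that no regiochemical question arises in the coupling. Setting out from bromide 14, Stille coupling with allyltributylstannane (Pd(P(t-Bu)3)2, dioxane, 100 °C) should give 5,7-bis(benzyloxy)-3-[2,4-bis(benzyloxy)-5-methoxy-6-(prop-2-en-1-yl)phenyl]chromen-4-one F2. Olefin cross-metathesis with excess 2-methylbut-2-ene (second-generation Grubbs catalyst, CH2Cl2, 40 °C) should then turn the allyl group into the prenyl group and return to 16.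

Step 10. The prenyl alkene may add HCl or be alkylated by benzyl cations during the Lewis-acid debenzylation, and the product may be lost in the last step. The fallback removes the benzyl ethers before any alkene is present. Setting out from bromide 14, BCl3 and pentamethylbenzene in CH2Cl2 at −78 °C should give 3-(2-bromo-4,6-dihydroxy-3-methoxyphenyl)-5,7-dihydroxychromen-4-one F3. Ac2O, pyridine and catalytic DMAP should convert it into the tetraacetate 3-[4,6-bis(acetyloxy)-2-bromo-3-methoxyphenyl]-4-oxochromene-5,7-diyl diacetate F4. Suzuki–Miyaura coupling with 15 under anhydrous conditions (Pd(dppf)Cl2, CsF, THF, 65 °C) should give the prenylated tetraacetate 3-[4,6-bis(acetyloxy)-3-methoxy-2-(3-methylbut-2-en-1-yl)phenyl]-4-oxochromene-5,7-diyl diacetate F5. Methanolysis (K2CO3, MeOH, 0 °C to rt) should then remove all acetates under conditions harmless to the prenyl group and arrive at target 17; any acetate lost during the coupling is of no consequence.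

Further compounds
F1 | step 8 | 5,7-bis(benzyloxy)-2-[2,4-bis(benzyloxy)-6-bromo-5-methoxyphenyl]chroman-4-one (racemic) | O=C1CC(c2c(OCc3ccccc3)cc(OCc3ccccc3)c(OC)c2Br)Oc2cc(OCc3ccccc3)cc(OCc3ccccc3)c12
F2 | step 9 | 5,7-bis(benzyloxy)-3-[2,4-bis(benzyloxy)-5-methoxy-6-(prop-2-en-1-yl)phenyl]chromen-4-one | O=c1c(-c2c(OCc3ccccc3)cc(OCc3ccccc3)c(OC)c2CC=C)coc2cc(OCc3ccccc3)cc(OCc3ccccc3)c12
F3 | step 10 | 3-(2-bromo-4,6-dihydroxy-3-methoxyphenyl)-5,7-dihydroxychromen-4-one | COc1c(O)cc(O)c(-c2coc3cc(O)cc(O)c3c2=O)c1Br
F4 | step 10 | 3-[4,6-bis(acetyloxy)-2-bromo-3-methoxyphenyl]-4-oxochromene-5,7-diyl diacetate | COc1c(OC(C)=O)cc(OC(C)=O)c(-c2coc3cc(OC(C)=O)cc(OC(C)=O)c3c2=O)c1Br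
F5 | step 10 | 3-[4,6-bis(acetyloxy)-3-methoxy-2-(3-methylbut-2-en-1-yl)phenyl]-4-oxochromene-5,7-diyl diacetate | COc1c(OC(C)=O)cc(OC(C)=O)c(-c2coc3cc(OC(C)=O)cc(OC(C)=O)c3c2=O)c1CC=C(C)C
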